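The route rests on cutting the side chain at C5'–C6' and C7'–C8', the two bonds flanking the C6'=C7' enone. In that enone C5' and the C8' carbonyl are cis and the C6' methyl faces H7'. A single operation adds a C3'–C5' alkylcopper syn across propyne and acylates the vinylcopper with retention, so the less stable Z geometry is dictated by mechanism. The precursor is a three-carbon Grignard reagent whose C3' aldehyde is masked as a 1,3-dioxane. After unmasking, three operations set C1' (S) and the C2'=C3' E-alkene: enantioselective butenylation, inverting O-allylation of the coumarin pyranone ring at O4, and a [3,3] shift to C3.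

Key step: step 2

Remark: the side chain is numbered C1' (on coumarin C3) to C11' along the chain, and the target SMILES is read as 1'S, 2'E, 6'Z.

Step 1
Reactants: 1 2-(2-bromoethyl)-1,3-dioxane
Product: 2 [2-(1,3-dioxan-2-yl)ethyl]magnesium bromide (titrated stock solution)
Conditions: Mg turnings, cat. I2, THF (concentrated, about 1.5 M), 25–35 °C; used the same day
Reagents that add atoms: magnesium, [Mg]
Why: Grignard formation by insertion of magnesium into the primary C–Br bond, reliable here because the six-membered acetal resists the ring opening to a cyclopropyl ether that troubles acyclic and five-membered analogues; the concentrated solution keeps the THF load of step 2 small.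

Step 2
Reactants: 2 [2-(1,3-dioxan-2-yl)ethyl]magnesium bromide; 3 propyne; 4 isovaleryl chloride
Product: 7 (Z)-1-(1,3-dioxan-2-yl)-3,7-dimethyloct-3-en-5-one, via alkylcopper 5 (not isolated), via alkenylcopper 6 (not isolated)
Conditions: CuBr·SMe2 (1.0 equiv), Et2O–Me2S, −45 °C; 3 (excess, condensed in), −25 °C; then Pd(PPh3)4 (5 mol %), 4, −25 → 0 °C; cold aq NH4Cl (about pH 7)
Reagents that add atoms: CuBr·SMe2, Br[Cu].CSC (supplies the copper of 5 and 6 only; none remains in 7)
Why: Transmetalation of 2 to monovalent copper gives the non-basic alkylcopper–MgBr2 complex 5, which binds propyne and inserts through a four-centre syn carbometalation that places C5' on the methyl-bearing alkyne carbon (C6') and copper on the terminal carbon (C7'), so C5' and Cu are cis in 6. Zerovalent palladium then adds oxidatively to 4, takes the alkenyl group from copper with retention and forms C7'–C8' by reductive elimination, outrunning the slower and less clean uncatalysed acylation. The closest known reaction type is the Normant carbocupration of terminal alkynes by alkylcopper–magnesium halide reagents combined with palladium-catalysed acylation of the alkenylcopper by an acid chloride. No ring is closed and no stereocentre is created; the only stereochemical element, the Z C6'=C7' bond, is controlled by syn addition followed by retention. The step needs regioselectivity (the steric and electronic bias of a terminal alkyne sends copper to the CH terminus), addition rather than deprotonation of propyne (equimolar Cu and Mg, ether–Me2S medium, little THF) and preserved geometry (6 kept below about −10 °C, cold near-neutral quench). The dioxane is inert to organocopper, MgBr2 and the acid chloride at these temperatures and carries C3' forward at the aldehyde oxidation level.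

Step 3
Reactants: 7 (Z)-1-(1,3-dioxan-2-yl)-3,7-dimethyloct-3-en-5-one
Product: 8 (Z)-4,8-dimethyl-6-oxonon-4-enal
Conditions: p-TsOH·H2O (10 mol %), acetone–H2O (10:1), 40 °C, stopped when 7 is consumed; cold aq NaHCO3
Reagents that add atoms: water, O
Why: Acid-catalysed acetal hydrolysis through the oxocarbenium ion, run with catalytic acid in a water-poor medium so that unimolecular acetal cleavage stays much faster than water addition–elimination or protonation–rotation at the Z-enone.

Step 4
Reactants: 8 (Z)-4,8-dimethyl-6-oxonon-4-enal; 9 but-2-yne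
Product: 12 (5Z,9S,10E)-9-hydroxy-2,6,10-trimethyldodeca-5,10-dien-4-one, via alkenylborane 10 (not isolated), via alkenylzinc 11 (not isolated)
Conditions: 9, Cy2BH (preformed solid, slight deficit relative to 9), toluene, 0 → 23 °C; Me2Zn, (+)-MIB [(2R)-3-exo-morpholinoisoborneol, 5 mol %], −78 °C; 8 added slowly, −20 → 0 °C; aqueous quench, no oxidative work-up
Reagents that add atoms: dicyclohexylborane, B(C1CCCCC1)C1CCCCC1 (appears in 10 only); dimethylzinc, C[Zn]C (appears in 11 only)
Why: Syn hydroboration of the symmetrical alkyne, boron-to-zinc exchange with retention and amino-alkoxide-catalysed asymmetric alkenylzinc 1,2-addition; the (+)-MIB zinc chelate should deliver the (E)-butenyl group to the Re face of the aldehyde (the mirror image of the Si-face delivery established for (−)-MIB), setting C3' as S, while the alkenylzinc ignores the hindered β,β-disubstituted enone.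

Step 5
Reactants: 12 (5Z,9S,10E)-9-hydroxy-2,6,10-trimethyldodeca-5,10-dien-4-one; 13 4-hydroxy-7-methoxycoumarin
Product: 14 7-methoxy-4-{[(2E,4R,7Z)-3,7,11-trimethyl-9-oxododeca-2,7-dien-4-yl]oxy}-2H-chromen-2-one
Conditions: PPh3, DIAD (betaine preformed at 0 °C so that no free phosphine meets the enone), then 13 and 12, THF, 0 → 15 °C; chromatography on deactivated silica
Reagents that add atoms: none
Why: Mitsunobu reaction in which the acidic enol of 13 protonates the betaine and its O4 displaces the C3' oxyphosphonium group by SN2 with inversion (S to R) under neutral conditions that spare the Z-enone; alkylation at the lactone carbonyl oxygen would be harmless, since a [3,3] shift from either oxygen ends at C3 with the same sense of chirality transfer.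

Step 6
Reactants: 14 7-methoxy-4-{[(2E,4R,7Z)-3,7,11-trimethyl-9-oxododeca-2,7-dien-4-yl]oxy}-2H-chromen-2-one
Product: 16 4-hydroxy-7-methoxy-3-[(2S,3E,7Z)-3,7,11-trimethyl-9-oxododeca-3,7-dien-2-yl]-2H-chromen-2-one (target), via keto tautomer 15 (not isolated)
Conditions: toluene (dilute, degassed), 100 °C, base-washed glass
Reagents that add atoms: none
Why: Claisen rearrangement of a 4-allyloxycoumarin, a [3,3]-sigmatropic shift that is suprafacial on the allyl unit; with the C4' chain pseudo-equatorial the C3'–O bond breaks and the C1'–C3 bond forms on the same allyl face, converting (R)-C3' plus the E C1'=C2' bond into (S)-C1' plus the E C2'=C3' bond, and enolisation of 15 makes the step irreversible and erases the irrelevant C3 centre.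

Compound list
1 | 2-(2-bromoethyl)-1,3-dioxane | BrCCC1OCCCO1 | starting material
2 | [2-(1,3-dioxan-2-yl)ethyl]magnesium bromide | Br[Mg]CCC1OCCCO1 | intermediate
3 | propyne | CC#C | starting material
4 | isovaleryl chloride (3-methylbutanoyl chloride) | CC(C)CC(=O)Cl | starting material
5 | [2-(1,3-dioxan-2-yl)ethyl]copper (present as its MgBr2/Me2S complex) | [Cu]CCC1OCCCO1 | intermediate
6 | [(Z)-4-(1,3-dioxan-2-yl)-2-methylbut-1-en-1-yl]copper (C5' and Cu cis) | O1CCCOC1CC/C(C)=C\[Cu] | intermediate
7 | (Z)-1-(1,3-dioxan-2-yl)-3,7-dimethyloct-3-en-5-one | O1CCCOC1CC/C(C)=C\C(=O)CC(C)C | intermediate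
8 | (Z)-4,8-dimethyl-6-oxonon-4-enal | O=CCC/C(C)=C\C(=O)CC(C)C | intermediate
9 | but-2-yne | CC#CC | starting material
10 | [(Z)-but-2-en-2-yl]dicyclohexylborane (B cis to H, methyls cis) | C/C=C(C)/B(C1CCCCC1)C1CCCCC1 | intermediate
11 | [(E)-but-2-en-2-yl](methyl)zinc (Zn cis to H, methyls cis) | C/C=C(C)/[Zn]C | intermediate
12 | (5Z,9S,10E)-9-hydroxy-2,6,10-trimethyldodeca-5,10-dien-4-one | C/C=C(C)/[C@@H](O)CC/C(C)=C\C(=O)CC(C)C | intermediate
13 | 4-hydroxy-7-methoxycoumarin | COc1ccc2c(O)cc(=O)oc2c1 | starting material
14 | 7-methoxy-4-{[(2E,4R,7Z)-3,7,11-trimethyl-9-oxododeca-2,7-dien-4-yl]oxy}-2H-chromen-2-one | C/C=C(C)/[C@H](Oc1cc(=O)oc2cc(OC)ccc12)CC/C(C)=C\C(=O)CC(C)C | intermediate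
15 | 7-methoxychromane-2,4-dione carrying the side chain of 16 at C3 (keto tautomer of 16; C1' arranged in space as in 16, C3 not defined) | COc1ccc2C(=O)C([C@@H](C)/C(C)=C/CC/C(C)=C\C(=O)CC(C)C)C(=O)Oc2c1 | intermediate
16 | 4-hydroxy-7-methoxy-3-[(2S,3E,7Z)-3,7,11-trimethyl-9-oxododeca-3,7-dien-2-yl]-2H-chromen-2-one | COc1ccc2c(O)c([C@@H](C)/C(C)=C/CC/C(C)=C\C(=O)CC(C)C)c(=O)oc2c1 | target

Total step count: 6. Longest linear sequence: 6 (1 → 2 → 7 → 8 → 12 → 14 → 16).

Steps most likely to fail

Step 2.
- Risk: insertion of the acetal-chelated, partly THF-solvated alkylcopper into propyne may be too slow. Deprotonation of propyne, thermal decay of the alkylcopper and direct acylation of unreacted alkylcopper would then take over. Geometry may also leak if the alkenylcopper warms.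
- Fallback: it sets out from 1 and returns at 7, and it builds the Z-olefin by conjugate addition, bringing in the C6' methyl as the nucleophile.
- Alkylation of LiC≡CH·H2NCH2CH2NH2 with 1 in DMSO should give 2-(but-3-yn-1-yl)-1,3-dioxane F1.
- n-BuLi followed by methyl chloroformate should give methyl 5-(1,3-dioxan-2-yl)pent-2-ynoate F2.
- Me2CuLi in THF at −78 °C with cold protonation adds methyl and copper syn. This leaves C5' cis to the ester in methyl (Z)-5-(1,3-dioxan-2-yl)-3-methylpent-2-enoate F3.
- MeNHOMe·HCl with i-PrMgCl should give (Z)-5-(1,3-dioxan-2-yl)-N-methoxy-N,3-dimethylpent-2-enamide F4, and i-BuMgBr converts it into 7.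

Step 5.
- Risk: slow SN2 displacement at the hindered C3' may let other pathways compete, with loss of material or of configurational purity. These are SN2' attack at C1', C-alkylation at coumarin C3, elimination, and ionisation of the allylic oxyphosphonium ion.
- Fallback: it sets out from 12 and returns at 14. It uses the Mukaiyama oxidation–reduction condensation, which activates the alcohol through an isolable phosphinite and no azodicarboxylate.
- Ph2PCl, Et3N and cat. DMAP in CH2Cl2 should give (5Z,9S,10E)-9-[(diphenylphosphanyl)oxy]-2,6,10-trimethyldodeca-5,10-dien-4-one F11.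
- F11, treated with 13 and 2,6-dimethyl-1,4-benzoquinone in CH2Cl2 at room temperature, should deliver 14 with inversion.

Step 3.
- Risk: opening of the robust six-membered acetal may demand enough acid and time for Z to E isomerisation of the enone, by protonation–rotation or by water addition–elimination.
- Fallback: it sets out from 3 and 4 and returns at 8. C3' passes through the key step one oxidation level lower, as a silyl ether, so no acetal has to be opened next to the Z-enone.
- Commercial (3-bromopropoxy)(tert-butyl)dimethylsilane F5 is converted with Mg in Et2O into [3-(tert-butyldimethylsilyloxy)propyl]magnesium bromide F6.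
- Under the conditions of step 2, F6 passes through [3-(tert-butyldimethylsilyloxy)propyl]copper F7 and [(Z)-5-(tert-butyldimethylsilyloxy)-2-methylpent-1-en-1-yl]copper F8 to (Z)-9-[(tert-butyldimethylsilyl)oxy]-2,6-dimethylnon-5-en-4-one F9.
- HF·pyridine in THF at 0 °C should free (Z)-9-hydroxy-2,6-dimethylnon-5-en-4-one F10.
- Dess–Martin periodinane buffered with NaHCO3 oxidises F10 to 8.

Further compounds
F1 | step 2 | 2-(but-3-yn-1-yl)-1,3-dioxane | C#CCCC1OCCCO1
F2 | step 2 | methyl 5-(1,3-dioxan-2-yl)pent-2-ynoate | COC(=O)C#CCCC1OCCCO1
F3 | step 2 | methyl (Z)-5-(1,3-dioxan-2-yl)-3-methylpent-2-enoate | O1CCCOC1CC/C(C)=C\C(=O)OC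
F4 | step 2 | (Z)-5-(1,3-dioxan-2-yl)-N-methoxy-N,3-dimethylpent-2-enamide | O1CCCOC1CC/C(C)=C\C(=O)N(C)OC
F5 | step 3 | (3-bromopropoxy)(tert-butyl)dimethylsilane | BrCCCO[Si](C)(C)C(C)(C)C
F6 | step 3 | [3-(tert-butyldimethylsilyloxy)propyl]magnesium bromide | Br[Mg]CCCO[Si](C)(C)C(C)(C)C
F7 | step 3 | [3-(tert-butyldimethylsilyloxy)propyl]copper | [Cu]CCCO[Si](C)(C)C(C)(C)C
F8 | step 3 | [(Z)-5-(tert-butyldimethylsilyloxy)-2-methylpent-1-en-1-yl]copper | CC(C)(C)[Si](C)(C)OCCC/C(C)=C\[Cu]
F9 | step 3 | (Z)-9-[(tert-butyldimethylsilyl)oxy]-2,6-dimethylnon-5-en-4-one | CC(C)(C)[Si](C)(C)OCCC/C(C)=C\C(=O)CC(C)C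
F10 | step 3 | (Z)-9-hydroxy-2,6-dimethylnon-5-en-4-one | OCCC/C(C)=C\C(=O)CC(C)C
F11 | step 5 | (5Z,9S,10E)-9-[(diphenylphosphanyl)oxy]-2,6,10-trimethyldodeca-5,10-dien-4-one | C/C=C(C)/[C@@H](OP(c1ccccc1)c1ccccc1)CC/C(C)=C\C(=O)CC(C)C
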